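**Strategy.** Everything rests on the sp2–sp2 single bond between C12′ (the CH end of the ring B dienyne arm) and the methyl-bearing C13′. One stereoretentive Suzuki–Miyaura coupling of a C24 hexaenyl iodide (ring A to C13′) with a C16 dienynyl boronate (C12′ to ring B) completes the all-E C40 chain as the last step, on unprotected partners. It exploits the local twofold symmetry of the C13–C13′ dimethyltriene: C12–C13 and C12′–C13′ are equivalent, so one symmetric 2,7-diiodoocta-2,4,6-triene serves both ends. Ring A (cis-3,6-diol) and ring B (3′-hydroxy-7′,8′-yne) derive from the two enantiomers of phorenol, obtained from ketoisophorone by transfer hydrogenation.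

Key step: step 17

Remark on locants: carotenoid numbering is used, with ring A = C1–C6 (3,6-dihydroxy ε ring), chain C7–C15 and C15′–C7′, and ring B = C1′–C6′; the target is then (3S,6R,3′R).

Remark on the transfer hydrogenation: the (R,R)-catalyst is assumed to give (R)-phorenol by analogy with aryl ketones; if the sense is opposite, the two catalyst antipodes of steps 1 and 10 are exchanged.

**Ring A arm (steps 1–6)**

Step 1
Reactants: 1 ketoisophorone (2,6,6-trimethylcyclohex-2-ene-1,4-dione)
Product: 2 (4R)-4-hydroxy-2,6,6-trimethylcyclohex-2-en-1-one ((R)-phorenol)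
Conditions: RuCl[(R,R)-TsDPEN](p-cymene) (1 mol %), i-PrOH, 25 °C
Reagents that add atoms: none
Why: Noyori asymmetric transfer hydrogenation should reduce only the unhindered C4 carbonyl (the C1 carbonyl is flanked by the gem-dimethyl and the vinylic methyl groups), and the chiral ruthenium catalyst sets the carbinol centre (future C3) by catalyst control.

Step 2
Reactants: 2 (R)-phorenol; 3 (2E)-3-methylpent-2-en-4-yn-1-ol
Product: 5 (1R,4R)-1-[(3E)-5-hydroxy-3-methylpent-3-en-1-yn-1-yl]-2,6,6-trimethylcyclohex-2-ene-1,4-diol (ring hydroxyls trans), via dilithio enynol 4 (not isolated)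
Conditions: 3 (2.5 equiv), n-BuLi (5.0 equiv), THF, −78 to −20 °C; then 2, −78 to 0 °C; H2O quench
Reagents that add atoms: none
Why: 1,2-addition of the lithium acetylide to the enone carbonyl, where axial attack anti to the axial C6 methyl of the half-chair that keeps the C4–OLi group pseudoequatorial (its pseudoaxial form would be 1,3-diaxial with that methyl) should place the alkynyl group cis to the C4 oxygen and so set the tertiary centre (future C6) by substrate control.

Step 3
Reactants: 5 trans-diol enynol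
Product: 6 (2E)-5-[(1R,4S)-4-(benzoyloxy)-1-hydroxy-2,6,6-trimethylcyclohex-2-en-1-yl]-3-methylpent-2-en-4-yn-1-yl benzoate
Conditions: PPh3, DIAD, PhCO2H (2.5 equiv each), THF, 0 to 25 °C
Reagents that add atoms: benzoic acid, O=C(O)c1ccccc1
Why: Mitsunobu reaction in which SN2 attack of benzoate on the alkoxyphosphonium ion inverts the secondary allylic carbinol to the (S) configuration, now cis to the tertiary hydroxyl, while the primary alcohol is simply esterified and the tertiary alcohol does not react.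

Step 4
Reactants: 6 dibenzoate
Product: 7 (1R,4S)-1-[(1E,3E)-5-hydroxy-3-methylpenta-1,3-dien-1-yl]-2,6,6-trimethylcyclohex-2-ene-1,4-diol (ring hydroxyls cis)
Conditions: NaAlH2(OCH2CH2OMe)2 (7 equiv), THF, 0 to 25 °C; then H2O, aq. NaOH
Reagents that add atoms: none
Why: The aluminate bound to the propargylic tertiary oxygen delivers hydride in a trans-hydroalumination that should give the (E)-alkene (C7=C8) after protonolysis, and the same hydride reagent cleaves both benzoates reductively.

Step 5
Reactants: 7 cis-triol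
Product: 8 (2E,4E)-5-[(1R,4S)-1,4-dihydroxy-2,6,6-trimethylcyclohex-2-en-1-yl]-3-methylpenta-2,4-dienal
Conditions: TEMPO (10 mol %), PhI(OAc)2 (1.1 equiv), CH2Cl2/aq. pH 7 buffer, 0 °C
Reagents that add atoms: none
Why: Oxoammonium (TEMPO) oxidation is selective for the primary allylic alcohol over the secondary ring carbinol on steric grounds, and the buffered medium protects the acid-labile tertiary allylic hydroxyl.

Step 6
Reactants: 8 dienal
Product: 9 (1R,4S)-2,6,6-trimethyl-1-[(1E,3E,5E)-3-methyl-6-(4,4,5,5-tetramethyl-1,3,2-dioxaborolan-2-yl)hexa-1,3,5-trien-1-yl]cyclohex-2-ene-1,4-diol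
Conditions: Cl2CHBpin (2 equiv), CrCl2 (8 equiv), LiI (4 equiv), THF, 25 °C, dark
Reagents that add atoms: 2-(dichloromethyl)-4,4,5,5-tetramethyl-1,3,2-dioxaborolane, ClC(Cl)B1OC(C)(C)C(C)(C)O1
Why: Takai–Utimoto borylolefination, in which the geminal dichromium reagent adds to the aldehyde and eliminates to the (E)-alkenylboronate (C11=C12), and divalent chromium tolerates the free hydroxyls.

**Central unit and first coupling (steps 7–9)**

Step 7
Reactants: 10 (E)-1,2-dichloroethene; 11 propyne
Product: 13 (4E)-oct-4-ene-2,6-diyne, via chloroenyne 12 (not isolated)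
Conditions: 11 (3 equiv), Pd(PPh3)4 (5 mol %), CuI (10 mol %), n-BuNH2, THF, 25–40 °C, sealed vessel
Reagents that add atoms: none
Why: Twofold Sonogashira coupling of the two vinylic C–Cl bonds proceeds with retention of the (E)-geometry (future C15=C15′).

Step 8
Reactants: 13 enediyne
Product: 15 (2E,4E,6E)-2,7-diiodoocta-2,4,6-triene, via bis(zirconocene) triene 14 (not isolated)
Conditions: Cp2Zr(H)Cl (2.6 equiv), THF, 25–40 °C, dark; then I2 (2.4 equiv), 0 °C
Reagents that add atoms: iodine, II
Why: Syn-hydrozirconation should place zirconium on the less hindered, methyl-bearing carbon of each propynyl group, and iodinolysis with retention then gives the (2E,6E)-diiodide (future C13 and C13′).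

Step 9
Reactants: 9 ring A trienylboronate; 15 diiodotriene
Product: 16 (1R,4S)-1-[(1E,3E,5E,7E,9E,11E)-12-iodo-3,7-dimethyltrideca-1,3,5,7,9,11-hexaen-1-yl]-2,6,6-trimethylcyclohex-2-ene-1,4-diol
Conditions: 15 (3 equiv), Pd(PPh3)4 (5 mol %), TlOEt (1.5 equiv), THF/H2O 3:1, 25 °C, dark
Reagents that add atoms: none
Why: Suzuki–Miyaura coupling with retention at both alkenyl partners forms C12–C13, and the excess of the symmetric diiodide together with a readily dissociating triphenylphosphine catalyst should hold the reaction at mono-coupling, the unreacted 15 being recovered.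

**Ring B arm (steps 10–16)**

Step 10
Reactants: 1 ketoisophorone
Product: 17 (4S)-4-hydroxy-2,6,6-trimethylcyclohex-2-en-1-one ((S)-phorenol)
Conditions: RuCl[(S,S)-TsDPEN](p-cymene) (1 mol %), i-PrOH, 25 °C
Reagents that add atoms: none
Why: The same Noyori asymmetric transfer hydrogenation as in step 1 with the antipodal catalyst gives the enantiomeric carbinol (future C3′) by catalyst control.

Step 11
Reactants: 17 (S)-phorenol
Product: 18 (4S)-4-{[tert-butyl(dimethyl)silyl]oxy}-2,6,6-trimethylcyclohex-2-en-1-one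
Conditions: TBSCl, imidazole, DMF, 25 °C
Reagents that add atoms: tert-butyldimethylsilyl chloride, CC(C)(C)[Si](C)(C)Cl
Why: Standard silylation masks the secondary alcohol, whose alkoxide would otherwise be sulfonylated in step 12.

Step 12
Reactants: 18 silyl ether
Product: 20 (4R)-4-{[tert-butyl(dimethyl)silyl]oxy}-2,6,6-trimethylcyclohex-1-en-1-yl trifluoromethanesulfonate, via lithium enolate 19 (not isolated)
Conditions: LiBH(s-Bu)3 (1.1 equiv), THF, −78 °C; then PhNTf2 (1.2 equiv), −78 to 0 °C
Reagents that add atoms: N-phenylbis(trifluoromethanesulfonimide), O=S(=O)(N(c1ccccc1)S(=O)(=O)C(F)(F)F)C(F)(F)F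
Why: Conjugate hydride addition to the β-unsubstituted enone (1,2-attack is blocked by the flanking methyl groups) gives the tetrasubstituted enolate regiospecifically, which is O-sulfonylated to the enol triflate; the stereocentre is untouched and its descriptor changes to (R) only because the ring priorities change.

Step 13
Reactants: 20 enol triflate; 3 (2E)-3-methylpent-2-en-4-yn-1-ol
Product: 21 (2E)-5-[(4R)-4-{[tert-butyl(dimethyl)silyl]oxy}-2,6,6-trimethylcyclohex-1-en-1-yl]-3-methylpent-2-en-4-yn-1-ol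
Conditions: 3 (1.5 equiv), Pd(PPh3)4 (5 mol %), CuI (10 mol %), i-Pr2NH, DMF, 25–50 °C
Reagents that add atoms: none
Why: Sonogashira coupling of the hindered enol triflate with the terminal alkyne forms C6′–C7′ and installs the 7′,8′-triple bond of ring B directly.

Step 14
Reactants: 21 silyl ether
Product: 22 (1R)-4-[(3E)-5-hydroxy-3-methylpent-3-en-1-yn-1-yl]-3,5,5-trimethylcyclohex-3-en-1-ol
Conditions: HF·pyridine, THF/pyridine, 0 to 25 °C
Reagents that add atoms: none
Why: Fluoride cleaves the silyl ether under buffered conditions that leave the dienynol untouched.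

Step 15
Reactants: 22 diol
Product: 23 (2E)-5-[(4R)-4-hydroxy-2,6,6-trimethylcyclohex-1-en-1-yl]-3-methylpent-2-en-4-ynal
Conditions: MnO2 (20 equiv), CH2Cl2, 25 °C
Reagents that add atoms: none
Why: MnO2 oxidises only the primary allylic alcohol, since the ring carbinol at C3′ is not allylic.

Step 16
Reactants: 23 enynal
Product: 24 (1R)-3,5,5-trimethyl-4-[(3E,5E)-3-methyl-6-(4,4,5,5-tetramethyl-1,3,2-dioxaborolan-2-yl)hexa-3,5-dien-1-yn-1-yl]cyclohex-3-en-1-ol
Conditions: Cl2CHBpin (2 equiv), CrCl2 (8 equiv), LiI (4 equiv), THF, 25 °C, dark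
Reagents that add atoms: 2-(dichloromethyl)-4,4,5,5-tetramethyl-1,3,2-dioxaborolane, ClC(Cl)B1OC(C)(C)C(C)(C)O1
Why: Takai–Utimoto borylolefination as in step 6 should give the (E)-alkenylboronate (C11′=C12′) in the presence of the free hydroxyl.

**Union (step 17)**

Step 17
Reactants: 16 C24 hexaenyl iodide; 24 C16 dienynyl boronate
Product: 25 (3S,6R,3′R)-configured all-E target carotenoid triol
Conditions: Pd(OAc)2 (5 mol %), XPhos (10 mol %), aq. K3PO4 (3 equiv), THF, 25 °C, degassed, dark
Reagents that add atoms: none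
Why: Zerovalent palladium inserts into the C13′–I bond of 16 with retention, the base-activated boronate 24 transfers its C12′ dienynyl group to palladium with retention, and reductive elimination forms the C12′–C13′ bond. The closest known reaction type is the alkenyl–alkenyl Suzuki–Miyaura coupling used to assemble polyenes. No ring is closed and no stereocentre is formed; the (13′E) and (11′E) geometries are carried over unchanged from the syn-hydrozirconation of step 8 and the Takai–Utimoto olefination of step 16, and the three carbinol centres are remote and untouched. The step needs chemoselectivity for the single C(sp2)–I bond over the polyene, over the C7′≡C8′ alkyne (shielded by the C1′ gem-dimethyl group and the C9′ methyl) and over three free hydroxyls, which the mild aqueous phosphate medium at room temperature should provide; a basic rather than acidic medium also protects the tertiary, doubly allylic C6–OH of ring A from ionisation. Running at 25 °C in the dark should limit E/Z isomerisation of the product.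

**Compound list**

1 | ketoisophorone (2,6,6-trimethylcyclohex-2-ene-1,4-dione) | CC1=CC(=O)CC(C)(C)C1=O | starting material
2 | (4R)-4-hydroxy-2,6,6-trimethylcyclohex-2-en-1-one | CC1=C[C@H](O)CC(C)(C)C1=O | intermediate
3 | (2E)-3-methylpent-2-en-4-yn-1-ol | C#C/C(C)=C/CO | starting material
4 | dilithio derivative of 3 (lithium acetylide and lithium alkoxide) | [Li]C#C/C(C)=C/CO[Li] | intermediate
5 | (1R,4R)-1-[(3E)-5-hydroxy-3-methylpent-3-en-1-yn-1-yl]-2,6,6-trimethylcyclohex-2-ene-1,4-diol | CC1=C[C@H](O)CC(C)(C)[C@]1(O)C#C/C(C)=C/CO | intermediate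
6 | (2E)-5-[(1R,4S)-4-(benzoyloxy)-1-hydroxy-2,6,6-trimethylcyclohex-2-en-1-yl]-3-methylpent-2-en-4-yn-1-yl benzoate | CC1=C[C@@H](OC(=O)c2ccccc2)CC(C)(C)[C@]1(O)C#C/C(C)=C/COC(=O)c1ccccc1 | intermediate
7 | (1R,4S)-1-[(1E,3E)-5-hydroxy-3-methylpenta-1,3-dien-1-yl]-2,6,6-trimethylcyclohex-2-ene-1,4-diol | CC1=C[C@@H](O)CC(C)(C)[C@]1(O)/C=C/C(C)=C/CO | intermediate
8 | (2E,4E)-5-[(1R,4S)-1,4-dihydroxy-2,6,6-trimethylcyclohex-2-en-1-yl]-3-methylpenta-2,4-dienal | CC1=C[C@@H](O)CC(C)(C)[C@]1(O)/C=C/C(C)=C/C=O | intermediate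
9 | (1R,4S)-2,6,6-trimethyl-1-[(1E,3E,5E)-3-methyl-6-(4,4,5,5-tetramethyl-1,3,2-dioxaborolan-2-yl)hexa-1,3,5-trien-1-yl]cyclohex-2-ene-1,4-diol | CC1=C[C@@H](O)CC(C)(C)[C@]1(O)/C=C/C(C)=C/C=C/B1OC(C)(C)C(C)(C)O1 | intermediate
10 | (E)-1,2-dichloroethene | Cl/C=C/Cl | starting material
11 | propyne | CC#C | starting material
12 | (1E)-1-chloropent-1-en-3-yne | Cl/C=C/C#CC | intermediate
13 | (4E)-oct-4-ene-2,6-diyne | CC#C/C=C/C#CC | intermediate
14 | (2E,4E,6E)-octa-2,4,6-triene-2,7-diylbis[chlorobis(cyclopentadienyl)zirconium] | Cl[Zr](C1C=CC=C1)(C1C=CC=C1)/C(C)=C/C=C/C=C(\C)[Zr](Cl)(C1C=CC=C1)C1C=CC=C1 | intermediate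
15 | (2E,4E,6E)-2,7-diiodoocta-2,4,6-triene | I/C(C)=C/C=C/C=C(\C)I | intermediate
16 | (1R,4S)-1-[(1E,3E,5E,7E,9E,11E)-12-iodo-3,7-dimethyltrideca-1,3,5,7,9,11-hexaen-1-yl]-2,6,6-trimethylcyclohex-2-ene-1,4-diol | CC1=C[C@@H](O)CC(C)(C)[C@]1(O)/C=C/C(C)=C/C=C/C(C)=C/C=C/C=C(\C)I | intermediate
17 | (4S)-4-hydroxy-2,6,6-trimethylcyclohex-2-en-1-one | CC1=C[C@@H](O)CC(C)(C)C1=O | intermediate
18 | (4S)-4-{[tert-butyl(dimethyl)silyl]oxy}-2,6,6-trimethylcyclohex-2-en-1-one | CC1=C[C@@H](O[Si](C)(C)C(C)(C)C)CC(C)(C)C1=O | intermediate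
19 | lithium (4R)-4-{[tert-butyl(dimethyl)silyl]oxy}-2,6,6-trimethylcyclohex-1-en-1-olate | CC1=C(O[Li])C(C)(C)C[C@H](O[Si](C)(C)C(C)(C)C)C1 | intermediate
20 | (4R)-4-{[tert-butyl(dimethyl)silyl]oxy}-2,6,6-trimethylcyclohex-1-en-1-yl trifluoromethanesulfonate | CC1=C(OS(=O)(=O)C(F)(F)F)C(C)(C)C[C@H](O[Si](C)(C)C(C)(C)C)C1 | intermediate
21 | (2E)-5-[(4R)-4-{[tert-butyl(dimethyl)silyl]oxy}-2,6,6-trimethylcyclohex-1-en-1-yl]-3-methylpent-2-en-4-yn-1-ol | CC1=C(C#C/C(C)=C/CO)C(C)(C)C[C@H](O[Si](C)(C)C(C)(C)C)C1 | intermediate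
22 | (1R)-4-[(3E)-5-hydroxy-3-methylpent-3-en-1-yn-1-yl]-3,5,5-trimethylcyclohex-3-en-1-ol | CC1=C(C#C/C(C)=C/CO)C(C)(C)C[C@H](O)C1 | intermediate
23 | (2E)-5-[(4R)-4-hydroxy-2,6,6-trimethylcyclohex-1-en-1-yl]-3-methylpent-2-en-4-ynal | CC1=C(C#C/C(C)=C/C=O)C(C)(C)C[C@H](O)C1 | intermediate
24 | (1R)-3,5,5-trimethyl-4-[(3E,5E)-3-methyl-6-(4,4,5,5-tetramethyl-1,3,2-dioxaborolan-2-yl)hexa-3,5-dien-1-yn-1-yl]cyclohex-3-en-1-ol | CC1=C(C#C/C(C)=C/C=C/B2OC(C)(C)C(C)(C)O2)C(C)(C)C[C@H](O)C1 | intermediate
25 | (3S,6R,3′R)-target: all-E C40 triol with ring A = (1R,4S)-1,4-dihydroxy-2,6,6-trimethylcyclohex-2-en-1-yl and ring B = (4R)-4-hydroxy-2,6,6-trimethylcyclohex-1-en-1-yl joined to the chain through C7′≡C8′ | CC1=C[C@@H](O)CC(C)(C)[C@]1(O)/C=C/C(C)=C/C=C/C(C)=C/C=C/C=C(C)/C=C/C=C(\C)C#CC1=C(C)C[C@@H](O)CC1(C)C | target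

**Step count and risks**

Total step count: 17. Longest linear sequence: 8 steps (steps 1–6, 9 and 17; the ring B arm, steps 10–17, is equally long).

Steps most likely to fail:

1. Step 2, poor or reversed facial selectivity in the acetylide addition, which would erode the configuration at C6. The fallback sets out from 1 and comes back at 7, replacing steps 1–4. Ketalise the unhindered carbonyl of 1 with ethylene glycol and TsOH to 7,9,9-trimethyl-1,4-dioxaspiro[4.5]dec-6-en-8-one F1. Add the dilithio enynol 4 to obtain the racemic alkynyl carbinol ketal F2. Reduce the propargylic alkyne with NaAlH2(OCH2CH2OMe)2 to the racemic dienyl carbinol ketal F3. Hydrolyse the ketal with dilute HCl in acetone to the racemic hydroxy enone F4. Reduce the enone carbonyl under catalyst control (RuCl[(S,S)-TsDPEN](p-cymene), HCO2H/Et3N, as for step 10), so that both enantiomers become (3S) carbinols, namely 7 and its trans-diol diastereomer F5, and separate the two by chromatography. This replaces 1,4-induction by reagent control plus diastereomer separation.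

2. Step 3, competing elimination to the cyclohexadiene, SN2′ attack or closure of the tertiary hydroxyl onto C3 in place of clean Mitsunobu inversion. The fallback sets out from 5 and comes back at 7. Reduce 5 with NaAlH2(OCH2CH2OMe)2 to the (1R,4R) trans-diol dienyl triol F6. Oxidise both allylic alcohols with MnO2 to the (6R)-hydroxy keto aldehyde F7. Reduce both carbonyls with catecholborane and the enantiomer of the 2-methyl-CBS-oxazaborolidine that delivers the (3S) ring carbinol (Corey–Bakshi–Shibata reduction), which returns 7.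

3. Step 9, loss of mono-selectivity, because palladium released after the first coupling may insert into the second C–I bond of the same triene and give the doubly coupled product. The fallback sets out from 13 and comes back at 16. Treat 13 with one equivalent of Cp2Zr(H)Cl and then I2 to obtain the mono-iodide (2E,4E)-2-iodoocta-2,4-dien-6-yne F8. Couple F8 with 9 under the conditions of step 9 to give the propynyl-capped pentaenyne F9. Convert the remaining alkyne into the iodide by hydrozirconation (Cp2Zr(H)Cl in excess to saturate the two hydroxyls) and iodinolysis, which returns 16.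

Further compounds
F1 | step 2 | 7,9,9-trimethyl-1,4-dioxaspiro[4.5]dec-6-en-8-one | CC1=CC2(OCCO2)CC(C)(C)C1=O
F2 | step 2 | racemic 8-hydroxy-8-[(3E)-5-hydroxy-3-methylpent-3-en-1-yn-1-yl]-7,9,9-trimethyl-1,4-dioxaspiro[4.5]dec-6-ene | CC1=CC2(OCCO2)CC(C)(C)C1(O)C#C/C(C)=C/CO
F3 | step 2 | racemic 8-hydroxy-8-[(1E,3E)-5-hydroxy-3-methylpenta-1,3-dien-1-yl]-7,9,9-trimethyl-1,4-dioxaspiro[4.5]dec-6-ene | CC1=CC2(OCCO2)CC(C)(C)C1(O)/C=C/C(C)=C/CO
F4 | step 2 | racemic 4-hydroxy-4-[(1E,3E)-5-hydroxy-3-methylpenta-1,3-dien-1-yl]-3,5,5-trimethylcyclohex-2-en-1-one | CC1=CC(=O)CC(C)(C)C1(O)/C=C/C(C)=C/CO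
F5 | step 2 | (1S,4S)-1-[(1E,3E)-5-hydroxy-3-methylpenta-1,3-dien-1-yl]-2,6,6-trimethylcyclohex-2-ene-1,4-diol | CC1=C[C@@H](O)CC(C)(C)[C@@]1(O)/C=C/C(C)=C/CO
F6 | step 3 | (1R,4R)-1-[(1E,3E)-5-hydroxy-3-methylpenta-1,3-dien-1-yl]-2,6,6-trimethylcyclohex-2-ene-1,4-diol | CC1=C[C@H](O)CC(C)(C)[C@]1(O)/C=C/C(C)=C/CO
F7 | step 3 | (2E,4E)-5-[(1R)-1-hydroxy-2,6,6-trimethyl-4-oxocyclohex-2-en-1-yl]-3-methylpenta-2,4-dienal | CC1=CC(=O)CC(C)(C)[C@]1(O)/C=C/C(C)=C/C=O
F8 | step 9 | (2E,4E)-2-iodoocta-2,4-dien-6-yne | I/C(C)=C/C=C/C#CC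
F9 | step 9 | (1R,4S)-1-[(1E,3E,5E,7E,9E)-3,7-dimethyltrideca-1,3,5,7,9-pentaen-11-yn-1-yl]-2,6,6-trimethylcyclohex-2-ene-1,4-diol | CC1=C[C@@H](O)CC(C)(C)[C@]1(O)/C=C/C(C)=C/C=C/C(C)=C/C=C/C#CC
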